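The flavone is disconnected through ring C at O1–C8a, C4–C4a and O1–C2, so that ring A arrives as an aryne and C2–C4 as a β-methoxyacrylic acid. The feature exploited is that C4a and C8a are neighbouring ring-A carbons bearing the C4 carbonyl and O1, with the C5 oxygen flanking C4a to polarise an aryne spanning C4a–C8a. In one operation the aryne enters the carboxyl C–O bond and the phenoxide released displaces the β-methoxy group, closing the pyranone with the C3 methoxy group in place. The precursors are a benzyl-protected o-silylaryl triflate, unsubstituted at the future C8, and (Z)-2,3-dimethoxy-3-(4-methoxyphenyl)acrylic acid.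

Key step: step 10

Assumption: enol ether 14 and acid 15 are drawn as the Z isomers (vinylic methoxy groups cis), taken to be the main outcome of O-methylation of a non-chelated enolate; an E/Z mixture could be carried forward, because both β-substituents lie outside the ring closed in step 10. 4-Methoxybenzoyl chloride is chosen as the acyl donor so that the acylation of the methoxyacetate enolate runs cold, and the benzoate is taken to the aldehyde level before the oxidative degradation to the phenol.

Step 1
Reactants: 1 methyl 3,5-dihydroxy-4-methoxybenzoate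
Product: 2 methyl 3,5-bis(benzyloxy)-4-methoxybenzoate
Conditions: BnBr (2.3 equiv), K2CO3, DMF, 60 °C
Reagents that add atoms: benzyl bromide BrCc1ccccc1
Why: Williamson ether synthesis, in which both phenoxides formed with K2CO3 are benzylated by SN2 while the methyl ester is inert.

Step 2
Reactants: 2 methyl 3,5-bis(benzyloxy)-4-methoxybenzoate
Product: 3 [3,5-bis(benzyloxy)-4-methoxyphenyl]methanol
Conditions: LiAlH4, THF, 0 °C
Reagents that add atoms: none
Why: Hydride reduction of the ester to the primary alcohol, which leaves the benzyl and methyl aryl ethers untouched.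

Step 3
Reactants: 3 [3,5-bis(benzyloxy)-4-methoxyphenyl]methanol
Product: 4 3,5-bis(benzyloxy)-4-methoxybenzaldehyde
Conditions: MnO2 (excess), CH2Cl2, rt
Reagents that add atoms: none
Why: Selective MnO2 oxidation of a benzylic alcohol, which should stop cleanly at the aldehyde.

Step 4
Reactants: 4 3,5-bis(benzyloxy)-4-methoxybenzaldehyde
Product: 6 3,5-bis(benzyloxy)-4-methoxyphenol, via aryl formate 5 (not isolated)
Conditions: mCPBA, CH2Cl2, 0 °C to rt; then K2CO3 (cat.), MeOH, rt
Reagents that add atoms: mCPBA OOC(=O)c1cccc(Cl)c1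
Why: Baeyer–Villiger (Dakin-type) oxidation, in which the electron-rich aryl group migrates in the Criegee adduct to give the formate that mild methanolysis cleaves to the phenol.

Step 5
Reactants: 6 3,5-bis(benzyloxy)-4-methoxyphenol
Product: 7 3,5-bis(benzyloxy)-2-bromo-4-methoxyphenol
Conditions: NBS (1.0 equiv), MeCN, −20 °C
Reagents that add atoms: N-bromosuccinimide BrN1C(=O)CCC1=O
Why: Electrophilic aromatic bromination directed by the free hydroxyl to its ortho position (para is blocked, and the two ortho sites are equivalent by symmetry), with one equivalent of NBS at low temperature limiting dibromination.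

Step 6
Reactants: 7 3,5-bis(benzyloxy)-2-bromo-4-methoxyphenol
Product: 10 3,5-bis(benzyloxy)-4-methoxy-2-(trimethylsilyl)phenyl trifluoromethanesulfonate, via trimethylsilyl ether 8 (not isolated), via lithium 2-silylphenoxide 9 (not isolated)
Conditions: (Me3Si)2NH, THF, 65 °C, evaporate; n-BuLi, THF, −100 to −78 °C; then Tf2O, −78 °C
Reagents that add atoms: hexamethyldisilazane C[Si](C)(C)N[Si](C)(C)C; triflic anhydride O=S(=O)(OS(=O)(=O)C(F)(F)F)C(F)(F)F
Why: O-silylation followed by bromine–lithium exchange triggers a 1,3 oxygen-to-carbon silyl shift (retro-Brook rearrangement), and the lithium phenoxide so formed is trapped by Tf2O, the standard entry to o-silylaryl triflates.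

Step 7
Reactants: 11 methyl methoxyacetate; 12 4-methoxybenzoyl chloride
Product: 13 methyl 2-methoxy-3-(4-methoxyphenyl)-3-oxopropanoate (racemic)
Conditions: 11 (2.1 equiv), LiN(SiMe3)2 (2.1 equiv), THF, −78 °C; then 12 (1.0 equiv), −78 to 0 °C; aq. NH4Cl
Reagents that add atoms: none
Why: Claisen-type C-acylation of the ester lithium enolate by the acid chloride, with the second enolate equivalent deprotonating the product to prevent double acylation; the new C2 stereocentre forms as a racemate and is erased in step 8.

Step 8
Reactants: 13 methyl 2-methoxy-3-(4-methoxyphenyl)-3-oxopropanoate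
Product: 14 methyl (Z)-2,3-dimethoxy-3-(4-methoxyphenyl)prop-2-enoate
Conditions: Cs2CO3, Me2SO4, DMF, 0 °C to rt
Reagents that add atoms: dimethyl sulfate COS(=O)(=O)OC
Why: O-alkylation of a β-ketoester enolate, favoured by the loosely paired cesium enolate in a dipolar aprotic solvent, the hard sulfate electrophile and the fully substituted α-carbon, and expected to give mainly the Z enol ether from the non-chelated enolate.

Step 9
Reactants: 14 methyl (Z)-2,3-dimethoxy-3-(4-methoxyphenyl)prop-2-enoate
Product: 15 (Z)-2,3-dimethoxy-3-(4-methoxyphenyl)prop-2-enoic acid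
Conditions: LiOH·H2O, THF/MeOH/H2O, 50 °C; then 1 M HCl to pH 3, 0 °C
Reagents that add atoms: lithium hydroxide [Li+].[OH-]
Why: Ester saponification at the carbonyl, the hindered tetrasubstituted β-carbon resisting conjugate attack, with cold, mildly acidic work-up sparing the enol ether.

Step 10
Reactants: 10 3,5-bis(benzyloxy)-4-methoxy-2-(trimethylsilyl)phenyl trifluoromethanesulfonate; 15 (Z)-2,3-dimethoxy-3-(4-methoxyphenyl)prop-2-enoic acid
Product: 18 5,7-bis(benzyloxy)-3,6-dimethoxy-2-(4-methoxyphenyl)-4H-chromen-4-one, via aryne 16 (not isolated), via ortho-acylphenoxide 17 (not isolated)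
Conditions: 15 (1.0 equiv), 10 (1.5 equiv), CsF (4 equiv), THF, 125 °C, sealed tube
Reagents that add atoms: none
Why: Fluoride removes the silyl group and triflate departs to give aryne 16; the cesium carboxylate of 15 adds through oxygen to the aryne carbon remote from the flanking benzyloxy group, and the aryl anion left next to that oxygen attacks the adjacent ester carbonyl through a four-membered transition state that opens to ortho-acylphenoxide 17. The closest known reaction type is the insertion of arynes into the C–O bond of carboxylic acids, which gives o-hydroxyaryl ketones and, with unsaturated acids, chromanones and flavones. Ring C closes by 6-endo-trig oxa-Michael addition of the phenoxide to the β-carbon followed by E1cB loss of methoxide, so the alkene geometry of 15 does not matter. No stereocentre is formed. The step needs the carboxylate oxygen to bond at the future C8a and the acyl group to end at C4a; the inductively withdrawing benzyloxy group beside the triple bond (future C5) makes the distal carbon the electrophilic one and stabilises the anion at the future C4a, while the more remote oxygens should perturb this bias little. The usual ester conformation keeps the β-carbon away from the aryl anion, so acyl transfer should outrun conjugate attack by carbon.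

Step 11
Reactants: 18 5,7-bis(benzyloxy)-3,6-dimethoxy-2-(4-methoxyphenyl)-4H-chromen-4-one
Product: 19 5,7-bis(benzyloxy)-8-bromo-3,6-dimethoxy-2-(4-methoxyphenyl)-4H-chromen-4-one
Conditions: NBS (1.05 equiv), DMF, 0 °C to rt, dark
Reagents that add atoms: N-bromosuccinimide BrN1C(=O)CCC1=O
Why: Electrophilic aromatic bromination at C8, the only free ring-A carbon, activated by the ortho C7 oxygen, the para C5 oxygen and O1, whereas ring B is deactivated by conjugation with the pyranone.

Step 12
Reactants: 19 5,7-bis(benzyloxy)-8-bromo-3,6-dimethoxy-2-(4-methoxyphenyl)-4H-chromen-4-one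
Product: 20 5,7-bis(benzyloxy)-3,6,8-trimethoxy-2-(4-methoxyphenyl)-4H-chromen-4-one
Conditions: NaOMe (excess), CuBr (20 mol%), DMF/MeOH, 110 °C
Reagents that add atoms: sodium methoxide [Na+].[O-]C
Why: Ullmann-type copper-catalysed methoxylation of an aryl bromide, an established way to turn 8-bromoflavones into 8-methoxyflavones, under which benzyl ethers are stable.

Step 13
Reactants: 20 5,7-bis(benzyloxy)-3,6,8-trimethoxy-2-(4-methoxyphenyl)-4H-chromen-4-one
Product: 21 5,7-dihydroxy-3,6,8-trimethoxy-2-(4-methoxyphenyl)-4H-chromen-4-one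
Conditions: H2 (1 atm), 10% Pd/C, EtOAc/MeOH, rt
Reagents that add atoms: none
Why: Catalytic hydrogenolysis of the two benzyl aryl ethers, which should leave the methyl ethers and the tetrasubstituted C2–C3 alkene of the flavone untouched at ambient pressure.

Compound list
1 | methyl 3,5-dihydroxy-4-methoxybenzoate | COc1c(O)cc(C(=O)OC)cc1O | starting material
2 | methyl 3,5-bis(benzyloxy)-4-methoxybenzoate | COC(=O)c1cc(OCc2ccccc2)c(OC)c(OCc2ccccc2)c1 | intermediate
3 | [3,5-bis(benzyloxy)-4-methoxyphenyl]methanol | OCc1cc(OCc2ccccc2)c(OC)c(OCc2ccccc2)c1 | intermediate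
4 | 3,5-bis(benzyloxy)-4-methoxybenzaldehyde | O=Cc1cc(OCc2ccccc2)c(OC)c(OCc2ccccc2)c1 | intermediate
5 | 3,5-bis(benzyloxy)-4-methoxyphenyl formate (not isolated) | O=COc1cc(OCc2ccccc2)c(OC)c(OCc2ccccc2)c1 | intermediate
6 | 3,5-bis(benzyloxy)-4-methoxyphenol | Oc1cc(OCc2ccccc2)c(OC)c(OCc2ccccc2)c1 | intermediate
7 | 3,5-bis(benzyloxy)-2-bromo-4-methoxyphenol | Oc1cc(OCc2ccccc2)c(OC)c(OCc2ccccc2)c1Br | intermediate
8 | [3,5-bis(benzyloxy)-2-bromo-4-methoxyphenoxy]trimethylsilane (not isolated) | C[Si](C)(C)Oc1cc(OCc2ccccc2)c(OC)c(OCc2ccccc2)c1Br | intermediate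
9 | lithium 3,5-bis(benzyloxy)-4-methoxy-2-(trimethylsilyl)phenoxide (not isolated) | [Li+].[O-]c1cc(OCc2ccccc2)c(OC)c(OCc2ccccc2)c1[Si](C)(C)C | intermediate
10 | 3,5-bis(benzyloxy)-4-methoxy-2-(trimethylsilyl)phenyl trifluoromethanesulfonate | C[Si](C)(C)c1c(OS(=O)(=O)C(F)(F)F)cc(OCc2ccccc2)c(OC)c1OCc1ccccc1 | intermediate
11 | methyl methoxyacetate | COCC(=O)OC | starting material
12 | 4-methoxybenzoyl chloride | COc1ccc(C(=O)Cl)cc1 | starting material
13 | methyl 2-methoxy-3-(4-methoxyphenyl)-3-oxopropanoate (racemic) | COC(C(=O)OC)C(=O)c1ccc(OC)cc1 | intermediate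
14 | methyl (Z)-2,3-dimethoxy-3-(4-methoxyphenyl)prop-2-enoate | COC(=O)/C(OC)=C(/OC)c1ccc(OC)cc1 | intermediate
15 | (Z)-2,3-dimethoxy-3-(4-methoxyphenyl)prop-2-enoic acid | OC(=O)/C(OC)=C(/OC)c1ccc(OC)cc1 | intermediate
16 | 3,5-bis(benzyloxy)-4-methoxybenzyne, the 1,2-didehydroarene (not isolated) | COC1=C(OCc2ccccc2)C#CC=C1OCc1ccccc1 | intermediate
17 | (Z)-1-[2,4-bis(benzyloxy)-6-hydroxy-3-methoxyphenyl]-2,3-dimethoxy-3-(4-methoxyphenyl)prop-2-en-1-one, formed as its phenoxide (not isolated) | O=C(c1c(O)cc(OCc2ccccc2)c(OC)c1OCc1ccccc1)/C(OC)=C(/OC)c1ccc(OC)cc1 | intermediate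
18 | 5,7-bis(benzyloxy)-3,6-dimethoxy-2-(4-methoxyphenyl)-4H-chromen-4-one | COc1ccc(-c2oc3cc(OCc4ccccc4)c(OC)c(OCc4ccccc4)c3c(=O)c2OC)cc1 | intermediate
19 | 5,7-bis(benzyloxy)-8-bromo-3,6-dimethoxy-2-(4-methoxyphenyl)-4H-chromen-4-one | COc1ccc(-c2oc3c(Br)c(OCc4ccccc4)c(OC)c(OCc4ccccc4)c3c(=O)c2OC)cc1 | intermediate
20 | 5,7-bis(benzyloxy)-3,6,8-trimethoxy-2-(4-methoxyphenyl)-4H-chromen-4-one | COc1ccc(-c2oc3c(OC)c(OCc4ccccc4)c(OC)c(OCc4ccccc4)c3c(=O)c2OC)cc1 | intermediate
21 | 5,7-dihydroxy-3,6,8-trimethoxy-2-(4-methoxyphenyl)-4H-chromen-4-one | COc1ccc(-c2oc3c(OC)c(O)c(OC)c(O)c3c(=O)c2OC)cc1 | target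

Total step count: 13 (six to the silylaryl triflate, three to the acid, the key step, three to the target).
Longest linear sequence: 10 steps (steps 1 to 6, then 10 to 13).

Steps most likely to fail

Step 10. The hindered, weakly nucleophilic carboxylate may capture the aryne slowly, so that the aryne is consumed in other ways. The aryl anion may also be protonated before it transfers the acyl group, which would stop the sequence at the aryl ester. The fallback sets out from bromophenol 7 and acid 15 and comes back at 18. Steglich esterification (EDC·HCl, DMAP, CH2Cl2, rt) should give 3,5-bis(benzyloxy)-2-bromo-4-methoxyphenyl (Z)-2,3-dimethoxy-3-(4-methoxyphenyl)prop-2-enoate F1. Bromine–lithium exchange (n-BuLi, THF, −100 °C) then generates the same ortho-aryl anion at a position fixed by the bromine and with no proton source present. An anionic Fries-type 1,3 oxygen-to-carbon acyl shift should deliver the phenoxide of 17, which on warming to rt (if needed K2CO3, DMF, 60 °C after work-up) should close ring C to 18.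

Step 8. The ambident enolate may be methylated at carbon instead of oxygen, giving the quaternary α-methyl ketoester. The fallback sets out from 13 and comes back at 14. Ketalisation (HC(OMe)3, MeOH, cat. H2SO4, reflux) should give methyl 2,3,3-trimethoxy-3-(4-methoxyphenyl)propanoate F2. Acid-catalysed elimination of methanol (cat. TsOH, toluene, reflux, methanol distilled off) then gives the conjugated enol ether 14. The new C–O bond is made by acetal formation at the ketone carbon, so no carbon alkylation is possible.

Step 12. Substitution at the hindered C8 may be slow, so that reductive loss of bromine and methoxide-induced opening of the pyranone ring compete. The fallback sets out from 19 and comes back at 20. Miyaura borylation (bis(pinacolato)diboron, PdCl2(dppf), KOAc, dioxane, 90 °C) should give 5,7-bis(benzyloxy)-3,6-dimethoxy-2-(4-methoxyphenyl)-8-(4,4,5,5-tetramethyl-1,3,2-dioxaborolan-2-yl)-4H-chromen-4-one F3. Mild oxidation (NaBO3·4H2O, THF/H2O, rt) should give 5,7-bis(benzyloxy)-8-hydroxy-3,6-dimethoxy-2-(4-methoxyphenyl)-4H-chromen-4-one F4. Williamson methylation (MeI, K2CO3, acetone, reflux) then gives 20.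

Further compounds
F1 | step 10 | 3,5-bis(benzyloxy)-2-bromo-4-methoxyphenyl (Z)-2,3-dimethoxy-3-(4-methoxyphenyl)prop-2-enoate | O=C(Oc1cc(OCc2ccccc2)c(OC)c(OCc2ccccc2)c1Br)/C(OC)=C(/OC)c1ccc(OC)cc1
F2 | step 8 | methyl 2,3,3-trimethoxy-3-(4-methoxyphenyl)propanoate (racemic) | COC(=O)C(OC)C(OC)(OC)c1ccc(OC)cc1
F3 | step 12 | 5,7-bis(benzyloxy)-3,6-dimethoxy-2-(4-methoxyphenyl)-8-(4,4,5,5-tetramethyl-1,3,2-dioxaborolan-2-yl)-4H-chromen-4-one | COc1ccc(-c2oc3c(B4OC(C)(C)C(C)(C)O4)c(OCc4ccccc4)c(OC)c(OCc4ccccc4)c3c(=O)c2OC)cc1
F4 | step 12 | 5,7-bis(benzyloxy)-8-hydroxy-3,6-dimethoxy-2-(4-methoxyphenyl)-4H-chromen-4-one | COc1ccc(-c2oc3c(O)c(OCc4ccccc4)c(OC)c(OCc4ccccc4)c3c(=O)c2OC)cc1
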